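A small charge of free catalyst, 2.1 mol% of the starting material, has to turn over many times here, so count target per catalyst.

common to all: free catalyst 2.1 mol%
- midnight: starting material 20 mM; second substrate 1 equiv; run made earlier
- spring: starting material 30 mM; second substrate 1 equiv; run made earlier
- oak: starting material 20 mM; second substrate 1.00 equiv (fed, over 15 min); all else is in the flask from the start; the feed brings no volume worth counting; time 20 min
- cedar: starting material 20 mM; second substrate 1.00 equiv; everything together at the start; time 20 min
- alder: starting material 20 mM (fed, over 15 min); second substrate 1.00 equiv; all else is in the flask from the start; the feed brings no volume worth counting; time 20 min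

| run | time / min | target / % | starting material / % |
|---|---|---|---|
| midnight | 1.50 | 2 | 97 |
| midnight | 3.00 | 2 | 96 |
| midnight | 6.00 | 9 | 96 |
| midnight | 10.0 | 11 | 91 |
| midnight | 20.0 | 33 | 68 |
| spring | 1.33 | 1 | 99 |
| spring | 2.50 | 4 | 100 |
| spring | 4.00 | 2 | 97 |
| spring | 5.00 | 6 | 98 |
| spring | 6.00 | 8 | 96 |

(scatter of a reading: 1.5 percentage points)

- the flask that comes out highest in amount of target, in percent of the starting material charged, or "all alike" when all lie within 1.5 percentage points (oak / cedar / alder / all alike)
- target at the end, in percent of the starting material charged, oak
- target at the end, in percent of the starting material charged, cedar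
- target at the end, in percent of the starting material charged, alder

- a reading or a percentage of target counts all its forms, free or not

Midnight and spring differ in concentration, 20 mM against 30 mM, at one loading, yet at 6.00 min they read 9% and 8% of the charge, within the scatter of 1.5 percentage points. So freeze the early turnover frequency, the fraction of the charge made into target per minute per fraction of catalyst, read up to 10.0 min of midnight:

early: 11% / (10.0 min × 2.1 mol%) = 0.524 min⁻¹

late, 10.0 min to 20.0 min: 1.05 min⁻¹

The late reading is about twice the early one. Now solve two extreme flasks, one slow throughout and one fast throughout:

slow: 0.524 min⁻¹ × 2.1 mol% × 20 min = 22.0%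

fast: 1.05 min⁻¹ × 2.1 mol% × 20 min = 44.0%

Midnight started slow and sped up, so put cedar, its repeat, between them at the reading 33%. In alder the feed brings 0.0667 min⁻¹ of the charge, more than the fast extreme draws, 0.0221 min⁻¹, so keep alder inside the same bracket. Place oak there too. Both runs were equimolar, so they do not separate the roles of the two substrates, and the top end is a window average, which makes it soft.

The forecast gave 25% for oak, 32% for cedar and 25% for alder, and chose cedar: “If activation holds, starving the flask early delays build-up”.

The flasks give 51.8% in oak, 33.0% in cedar and 27.7% in alder.

    crystals ⇌ target, rate k1*(cs1 - [target]) while solid is left; crystals form when [target] > cs1 (solubility = 0.330 mM, k = 0.176 s⁻¹)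
    second substrate + free catalyst ⇌ catalyst intermediate B (K = 8900 M⁻¹, k = 82.9 M⁻¹ s⁻¹)
    starting material + free catalyst ⇌ catalyst intermediate A (K = 77.0 M⁻¹, k = 23.5 M⁻¹ s⁻¹)
    catalyst intermediate B → free catalyst + second product (k = 0.0412 s⁻¹)
    catalyst intermediate A → free catalyst + target (k = 0.256 s⁻¹)

Alder lies inside the bracket, but oak stands 7.8 points above the fast extreme. Take the neighbour of alder charged with 5.2 mol% of free catalyst, and apply the same turnover frequencies. The slow extreme gives 54.5%, and the fast extreme passes the charge at 109%, so its ceiling is the charge itself. That neighbour ends at 99.5% target, with 0.509% of the starting material left.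

The data were computed on assumed constants, noise included.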